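**Retrosynthetic overview**

1. Target 28 ⇒ acid 27 ⇒ alcohol 25 (late oxidation and esterification). The (3E,5E)-diene is cut at C4–C5: Suzuki coupling of bicyclic vinyl iodide 17 with the Roche-ester-derived (R,E)-vinyl boronate 23, which carries the C2 stereocentre.
2. 17 ⇒ terminal alkyne 15 (carboalumination–iodination) ⇒ allylic bromide 11 + lithiated 1-(trimethylsilyl)propyne.
3. 11 ⇒ allylic alcohol 10 ⇒ enoate 9 ⇒ enol triflate 8 ⇒ cis-fused bicyclic β-keto ester 6.
4. 6 ⇒ acyclic (Z)-dienyl β-keto ester 5 by the proposed catalytic enantioselective proton-initiated bicyclisation. Ring A (gem-dimethyl ring) closes first and ring B (keto-ester ring) second in one cascade; the Z-olefin sets the cis fusion.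
5. 5 ⇒ neryl bromide 2 (from nerol 1) + methyl acetoacetate 3.

Assumption: the SMILES is read literally, i.e. a cis-fused decalin (H-4a and CH3-8a on the same face; 4aR,8aS), 2R, 3E,5E; the IDPi antipode that gives (4aR,8aS)-6 is the one used (written as S,S), and 6 is carried as its C-1 epimer/enol mixture because C-1 becomes sp2 in step 4.

**Route**

Step 1
Reactants: 1 nerol
Product: 2 neryl bromide [(2Z)-1-bromo-3,7-dimethylocta-2,6-diene]
Conditions: PBr3 (0.4 equiv), Et2O, −10 °C, 30 min; used crude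
Reagents that add atoms: phosphorus tribromide, BrP(Br)Br
Why: PBr3 bromination of the primary allylic alcohol (SN2 on the phosphite ester) at low temperature keeps the Z-trisubstituted olefin intact.

Step 2
Reactants: 3 methyl acetoacetate; 2 neryl bromide
Product: 5 methyl (6Z)-7,11-dimethyl-3-oxododeca-6,10-dienoate, via methyl acetoacetate dianion 4 (not isolated)
Conditions: NaH (1.1 equiv), THF, 0 °C; n-BuLi (1.05 equiv), 0 °C; then 2, 0 °C → rt; 1 M HCl quench
Reagents that add atoms: none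
Why: Weiler dianion alkylation: the more nucleophilic γ-carbon of the dianion displaces the primary allylic bromide (SN2) without touching the olefin geometry.

Step 3
Reactants: 5 (Z)-dienyl β-keto ester
Product: 6 methyl (4aR,8aS)-5,5,8a-trimethyl-2-oxodecahydronaphthalene-1-carboxylate (cis-fused; C-1 epimers)
Conditions: chiral IDPi Brønsted acid (5 mol %; (S,S)-BINOL-derived imidodiphosphorimidate, 3,3′-aryl = 3,5-bis(trifluoromethyl)phenyl, N-SO2CF3 core), (CF3)3COH/CH2Cl2 4:1, −20 °C, 48–72 h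
Reagents that add atoms: none
Why: Proposed new method: the confined, strongly acidic IDPi protonates the terminal 10,11-olefin of the folded substrate inside its chiral pocket while the enol OH/ester C=O of the β-keto ester is hydrogen-bonded to the phosphorimidate anion; the Z-6,7-olefin then adds anti (C6 to the incipient tertiary cation, C7 captured by the enol carbon), which for a Z-olefin gives the cis ring fusion (Stork–Eschenmoser stereospecificity), ring A closing before ring B, and the catalyst-controlled face of protonation fixes C4a and C8a as R and S; the closest known reaction types are the racemic SnCl4-promoted cyclisation of Z-olefinic β-keto esters to cis-fused decalones and IDPi-catalysed enantioselective proton-initiated cyclisations of E-polyenes terminated by hydroxyl groups.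

Step 4
Reactants: 6 cis-fused β-keto ester
Product: 8 methyl (4aR,8aS)-5,5,8a-trimethyl-2-{[(trifluoromethyl)sulfonyl]oxy}-3,4,4a,5,6,7,8,8a-octahydronaphthalene-1-carboxylate, via sodium enolate 7 (not isolated)
Conditions: NaH (1.2 equiv), CH2Cl2, 0 °C; then Tf2O (1.2 equiv), 0 °C
Reagents that add atoms: triflic anhydride, O=S(=O)(OS(=O)(=O)C(F)(F)F)C(F)(F)F
Why: O-sulfonylation of the β-keto ester enolate gives the conjugated enol triflate and removes the C-1 centre; C4a is not α to the ketone, so the cis fusion cannot epimerise.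

Step 5
Reactants: 8 enol triflate
Product: 9 methyl (4aR,8aS)-2,5,5,8a-tetramethyl-3,4,4a,5,6,7,8,8a-octahydronaphthalene-1-carboxylate
Conditions: MeMgBr (1.5 equiv), Fe(acac)3 (5 mol %), THF/NMP, −30 °C, 30 min
Reagents that add atoms: methylmagnesium bromide, C[Mg]Br
Why: Iron-catalysed Kumada-type cross-coupling of an activated alkenyl triflate with a methyl Grignard reagent is fast at −30 °C, so the hindered ester is not attacked.

Step 6
Reactants: 9 enoate
Product: 10 [(4aR,8aS)-2,5,5,8a-tetramethyl-3,4,4a,5,6,7,8,8a-octahydronaphthalen-1-yl]methanol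
Conditions: i-Bu2AlH (2.5 equiv), CH2Cl2, −78 → 0 °C; aq. potassium sodium tartrate work-up
Reagents that add atoms: none
Why: 1,2-Hydride reduction of the hindered enoate by the aluminium hydride gives the allylic alcohol and leaves the tetrasubstituted olefin alone.

Step 7
Reactants: 10 allylic alcohol
Product: 11 [(4aR,8aS)-2,5,5,8a-tetramethyl-3,4,4a,5,6,7,8,8a-octahydronaphthalen-1-yl]methyl bromide
Conditions: PBr3 (0.4 equiv), pyridine (cat.), Et2O, 0 °C; used crude
Reagents that add atoms: phosphorus tribromide, BrP(Br)Br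
Why: PBr3 bromination of the primary allylic alcohol (SN2 on the phosphite ester) keeps the more stable tetrasubstituted ring olefin in place.

Step 8
Reactants: 12 1-(trimethylsilyl)propyne; 11 allylic bromide
Product: 14 trimethyl{4-[(4aR,8aS)-2,5,5,8a-tetramethyl-3,4,4a,5,6,7,8,8a-octahydronaphthalen-1-yl]but-1-yn-1-yl}silane, via 3-(trimethylsilyl)propargyllithium 13 (not isolated)
Conditions: 12 (1.5 equiv), n-BuLi (1.4 equiv), THF, −78 → −20 °C; then 11, −78 °C → rt
Reagents that add atoms: none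
Why: The lithiated silylpropyne reacts at its propargylic carbon (the silyl group suppresses the allenyl pathway) in an SN2 alkylation of the primary allylic bromide, forming the C7–C8 bond of the side chain.

Step 9
Reactants: 14 silyl alkyne
Product: 15 4-[(4aR,8aS)-2,5,5,8a-tetramethyl-3,4,4a,5,6,7,8,8a-octahydronaphthalen-1-yl]but-1-yne
Conditions: K2CO3 (0.2 equiv), MeOH, rt
Reagents that add atoms: none
Why: Base-catalysed methanolysis of the alkynyl C–Si bond (protodesilylation) gives the terminal alkyne.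

Step 10
Reactants: 15 terminal alkyne
Product: 17 (1E)-1-iodo-2-methyl-4-[(4aR,8aS)-2,5,5,8a-tetramethyl-3,4,4a,5,6,7,8,8a-octahydronaphthalen-1-yl]but-1-ene, via E-alkenyldimethylalane 16 (not isolated)
Conditions: AlMe3 (2.0 equiv), Cp2ZrCl2 (0.25 equiv), CH2Cl2, 0 °C → rt; then I2 (1.2 equiv), THF, −30 → 0 °C
Reagents that add atoms: trimethylaluminium, C[Al](C)C; iodine, II
Why: Negishi zirconium-catalysed carboalumination adds Me–Al syn across the terminal alkyne (Me to the internal carbon) and iodinolysis with retention gives the E-trisubstituted vinyl iodide; the hindered ring olefin does not react.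

Step 11
Reactants: 18 methyl (S)-3-hydroxy-2-methylpropanoate
Product: 19 methyl (S)-3-[(tert-butyldimethylsilyl)oxy]-2-methylpropanoate
Conditions: TBSCl (1.1 equiv), imidazole (1.5 equiv), CH2Cl2, 0 °C → rt
Reagents that add atoms: tert-butyldimethylsilyl chloride, CC(C)(C)[Si](C)(C)Cl
Why: Silyl ether protection of the primary hydroxyl; the stereocentre, taken from the chiral pool, is not touched.

Step 12
Reactants: 19 silyl ether ester
Product: 21 (S)-3-[(tert-butyldimethylsilyl)oxy]-2-methylpropanal, via aluminium hemiacetal 20 (not isolated)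
Conditions: i-Bu2AlH (1.05 equiv), CH2Cl2, −78 °C; MeOH then aq. potassium sodium tartrate; used crude
Reagents that add atoms: none
Why: Partial ester reduction: at −78 °C the tetrahedral aluminium hemiacetal persists and collapses to the aldehyde only on work-up, which avoids over-reduction and α-epimerisation.

Step 13
Reactants: 21 aldehyde
Product: 22 (R)-tert-butyldimethyl[(2-methylbut-3-yn-1-yl)oxy]silane
Conditions: dimethyl (1-diazo-2-oxopropyl)phosphonate (1.3 equiv), K2CO3 (2 equiv), MeOH, 0 °C → rt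
Reagents that add atoms: Ohira–Bestmann reagent, COP(=O)(OC)C(=[N+]=[N-])C(C)=O
Why: Seyferth–Gilbert homologation in its Ohira–Bestmann variant converts the aldehyde into the terminal alkyne under mild carbonate conditions that preserve the α-methyl stereocentre (the descriptor changes to R only through CIP priorities).

Step 14
Reactants: 22 alkyne
Product: 23 (R,E)-tert-butyldimethyl{[2-methyl-4-(4,4,5,5-tetramethyl-1,3,2-dioxaborolan-2-yl)but-3-en-1-yl]oxy}silane
Conditions: pinacolborane (1.3 equiv), Cp2Zr(H)Cl (10 mol %), Et3N (10 mol %), neat, 60 °C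
Reagents that add atoms: pinacolborane, CC1(C)OBOC1(C)C
Why: Zirconium-catalysed syn hydroboration of the terminal alkyne places boron on the terminal carbon and gives the E-alkenyl boronate.

Step 15
Reactants: 17 vinyl iodide; 23 vinyl boronate
Product: 24 tert-butyldimethyl{[(2R,3E,5E)-2,6-dimethyl-8-[(4aR,8aS)-2,5,5,8a-tetramethyl-3,4,4a,5,6,7,8,8a-octahydronaphthalen-1-yl]octa-3,5-dien-1-yl]oxy}silane
Conditions: PdCl2(dppf) (5 mol %), K3PO4 (3 equiv, 3 M aq.), THF, rt → 40 °C, degassed
Reagents that add atoms: none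
Why: Suzuki–Miyaura sp2–sp2 coupling proceeds with retention of both olefin geometries to give the (3E,5E)-diene, while C2 is still at the non-acidic alcohol oxidation level.

Step 16
Reactants: 24 diene silyl ether
Product: 25 (2R,3E,5E)-2,6-dimethyl-8-[(4aR,8aS)-2,5,5,8a-tetramethyl-3,4,4a,5,6,7,8,8a-octahydronaphthalen-1-yl]octa-3,5-dien-1-ol
Conditions: HF·pyridine, pyridine, THF, 0 °C → rt
Reagents that add atoms: none
Why: Fluoride cleavage of the primary silyl ether under pyridine-buffered conditions that do not isomerise the diene.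

Step 17
Reactants: 25 dienyl alcohol
Product: 26 (2R,3E,5E)-2,6-dimethyl-8-[(4aR,8aS)-2,5,5,8a-tetramethyl-3,4,4a,5,6,7,8,8a-octahydronaphthalen-1-yl]octa-3,5-dienal
Conditions: Dess–Martin periodinane (1.3 equiv), pyridine (3 equiv), CH2Cl2, 0 °C, 30 min; short silica plug, used at once
Reagents that add atoms: none
Why: Dess–Martin oxidation under buffered, non-basic conditions gives the β,γ-unsaturated aldehyde without epimerisation at C2 or conjugation, provided it is used immediately.

Step 18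
Reactants: 26 dienyl aldehyde
Product: 27 (2R,3E,5E)-2,6-dimethyl-8-[(4aR,8aS)-2,5,5,8a-tetramethyl-3,4,4a,5,6,7,8,8a-octahydronaphthalen-1-yl]octa-3,5-dienoic acid
Conditions: NaClO2 (3 equiv), NaH2PO4 (4 equiv), 2-methyl-2-butene (20 equiv), t-BuOH/H2O, 0 °C
Reagents that add atoms: sodium chlorite, [Na+].[O-]Cl=O
Why: Pinnick oxidation at about pH 4, with 2-methyl-2-butene as hypochlorite scavenger, converts the aldehyde to the acid without touching the olefins or the α-stereocentre.

Step 19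
Reactants: 27 dienoic acid
Product: 28 methyl (2R,3E,5E)-2,6-dimethyl-8-[(4aR,8aS)-2,5,5,8a-tetramethyl-3,4,4a,5,6,7,8,8a-octahydronaphthalen-1-yl]octa-3,5-dienoate
Conditions: TMSCHN2 (1.5 equiv), toluene/MeOH 4:1, 0 °C, 20 min
Reagents that add atoms: (trimethylsilyl)diazomethane, C[Si](C)(C)C=[N+]=[N-]
Why: Diazoalkane O-methylation of the carboxylic acid is neutral, so no base is present that could epimerise C2 or move the diene into conjugation.

**Compound list**

1 | nerol, (2Z)-3,7-dimethylocta-2,6-dien-1-ol | CC(C)=CCC/C(C)=C\CO | starting material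
2 | neryl bromide, (2Z)-1-bromo-3,7-dimethylocta-2,6-diene | CC(C)=CCC/C(C)=C\CBr | intermediate
3 | methyl acetoacetate | COC(=O)CC(C)=O | starting material
4 | methyl acetoacetate dianion, sodium lithium salt (in situ) | [Na+].[Li+].COC([O-])=CC([O-])=C | intermediate
5 | methyl (6Z)-7,11-dimethyl-3-oxododeca-6,10-dienoate | COC(=O)CC(=O)CC/C=C(C)\CCC=C(C)C | intermediate
6 | methyl (4aR,8aS)-5,5,8a-trimethyl-2-oxodecahydronaphthalene-1-carboxylate (cis-fused; C-1 epimers/enol interconvert) | COC(=O)C1C(=O)CC[C@@H]2C(C)(C)CCC[C@]12C | intermediate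
7 | sodium enolate of 6 (in situ) | [Na+].COC(=O)C1=C([O-])CC[C@@H]2C(C)(C)CCC[C@]12C | intermediate
8 | methyl (4aR,8aS)-5,5,8a-trimethyl-2-{[(trifluoromethyl)sulfonyl]oxy}-3,4,4a,5,6,7,8,8a-octahydronaphthalene-1-carboxylate | COC(=O)C1=C(OS(=O)(=O)C(F)(F)F)CC[C@@H]2C(C)(C)CCC[C@]12C | intermediate
9 | methyl (4aR,8aS)-2,5,5,8a-tetramethyl-3,4,4a,5,6,7,8,8a-octahydronaphthalene-1-carboxylate | COC(=O)C1=C(C)CC[C@@H]2C(C)(C)CCC[C@]12C | intermediate
10 | [(4aR,8aS)-2,5,5,8a-tetramethyl-3,4,4a,5,6,7,8,8a-octahydronaphthalen-1-yl]methanol | OCC1=C(C)CC[C@@H]2C(C)(C)CCC[C@]12C | intermediate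
11 | [(4aR,8aS)-2,5,5,8a-tetramethyl-3,4,4a,5,6,7,8,8a-octahydronaphthalen-1-yl]methyl bromide | BrCC1=C(C)CC[C@@H]2C(C)(C)CCC[C@]12C | intermediate
12 | 1-(trimethylsilyl)propyne | CC#C[Si](C)(C)C | starting material
13 | 3-(trimethylsilyl)prop-2-yn-1-yllithium (in situ) | [Li]CC#C[Si](C)(C)C | intermediate
14 | trimethyl{4-[(4aR,8aS)-2,5,5,8a-tetramethyl-3,4,4a,5,6,7,8,8a-octahydronaphthalen-1-yl]but-1-yn-1-yl}silane | C[Si](C)(C)C#CCCC1=C(C)CC[C@@H]2C(C)(C)CCC[C@]12C | intermediate
15 | 4-[(4aR,8aS)-2,5,5,8a-tetramethyl-3,4,4a,5,6,7,8,8a-octahydronaphthalen-1-yl]but-1-yne | C#CCCC1=C(C)CC[C@@H]2C(C)(C)CCC[C@]12C | intermediate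
16 | dimethyl{(1E)-2-methyl-4-[(4aR,8aS)-2,5,5,8a-tetramethyl-3,4,4a,5,6,7,8,8a-octahydronaphthalen-1-yl]but-1-en-1-yl}alumane (in situ) | C[Al](C)/C=C(\C)CCC1=C(C)CC[C@@H]2C(C)(C)CCC[C@]12C | intermediate
17 | (1E)-1-iodo-2-methyl-4-[(4aR,8aS)-2,5,5,8a-tetramethyl-3,4,4a,5,6,7,8,8a-octahydronaphthalen-1-yl]but-1-ene | I/C=C(\C)CCC1=C(C)CC[C@@H]2C(C)(C)CCC[C@]12C | intermediate
18 | methyl (S)-3-hydroxy-2-methylpropanoate (Roche ester) | COC(=O)[C@@H](C)CO | starting material
19 | methyl (S)-3-[(tert-butyldimethylsilyl)oxy]-2-methylpropanoate | COC(=O)[C@@H](C)CO[Si](C)(C)C(C)(C)C | intermediate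
20 | diisobutylaluminium hemiacetal of 19, {(2S)-3-[(tert-butyldimethylsilyl)oxy]-1-methoxy-2-methylpropoxy}bis(2-methylpropyl)alumane (in situ) | COC(O[Al](CC(C)C)CC(C)C)[C@@H](C)CO[Si](C)(C)C(C)(C)C | intermediate
21 | (S)-3-[(tert-butyldimethylsilyl)oxy]-2-methylpropanal | O=C[C@@H](C)CO[Si](C)(C)C(C)(C)C | intermediate
22 | (R)-tert-butyldimethyl[(2-methylbut-3-yn-1-yl)oxy]silane | C#C[C@@H](C)CO[Si](C)(C)C(C)(C)C | intermediate
23 | (R,E)-tert-butyldimethyl{[2-methyl-4-(4,4,5,5-tetramethyl-1,3,2-dioxaborolan-2-yl)but-3-en-1-yl]oxy}silane | CC1(C)OB(/C=C/[C@@H](C)CO[Si](C)(C)C(C)(C)C)OC1(C)C | intermediate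
24 | tert-butyldimethyl{[(2R,3E,5E)-2,6-dimethyl-8-[(4aR,8aS)-2,5,5,8a-tetramethyl-3,4,4a,5,6,7,8,8a-octahydronaphthalen-1-yl]octa-3,5-dien-1-yl]oxy}silane | CC(C)(C)[Si](C)(C)OC[C@H](C)/C=C/C=C(\C)CCC1=C(C)CC[C@@H]2C(C)(C)CCC[C@]12C | intermediate
25 | (2R,3E,5E)-2,6-dimethyl-8-[(4aR,8aS)-2,5,5,8a-tetramethyl-3,4,4a,5,6,7,8,8a-octahydronaphthalen-1-yl]octa-3,5-dien-1-ol | OC[C@H](C)/C=C/C=C(\C)CCC1=C(C)CC[C@@H]2C(C)(C)CCC[C@]12C | intermediate
26 | (2R,3E,5E)-2,6-dimethyl-8-[(4aR,8aS)-2,5,5,8a-tetramethyl-3,4,4a,5,6,7,8,8a-octahydronaphthalen-1-yl]octa-3,5-dienal | O=C[C@H](C)/C=C/C=C(\C)CCC1=C(C)CC[C@@H]2C(C)(C)CCC[C@]12C | intermediate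
27 | (2R,3E,5E)-2,6-dimethyl-8-[(4aR,8aS)-2,5,5,8a-tetramethyl-3,4,4a,5,6,7,8,8a-octahydronaphthalen-1-yl]octa-3,5-dienoic acid | OC(=O)[C@H](C)/C=C/C=C(\C)CCC1=C(C)CC[C@@H]2C(C)(C)CCC[C@]12C | intermediate
28 | methyl (2R,3E,5E)-2,6-dimethyl-8-[(4aR,8aS)-2,5,5,8a-tetramethyl-3,4,4a,5,6,7,8,8a-octahydronaphthalen-1-yl]octa-3,5-dienoate | COC(=O)[C@H](C)/C=C/C=C(\C)CCC1=C(C)CC[C@@H]2C(C)(C)CCC[C@]12C | target

**Step count and risks**

Total steps: 19. Longest linear sequence: 15 steps (steps 1–10, then 15–19, from nerol). The Roche-ester branch is steps 11–14.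

The three steps most likely to fail:

Step 3 (the proposed new cyclisation). Risks are low enantioselectivity, O-cyclisation to a bicyclic enol ether, stepwise leakage to the trans-fused isomer, and catalyst inhibition by the keto ester. The fallback uses known chemistry, sets out from 2 and comes back at 10. Commercial (−)-menthyl acetoacetate (CC(=O)CC(=O)O[C@@H]1C[C@H](C)CC[C@H]1C(C)C) is converted with NaH then n-BuLi (THF, 0 °C) into the menthyl acetoacetate dianion F1 (not isolated), which is alkylated with 2 to give (1R,2S,5R)-menthyl (6Z)-7,11-dimethyl-3-oxododeca-6,10-dienoate F2. SnCl4 (2 equiv, CH2Cl2, 0 °C → rt), the established stoichiometric Lewis-acid cyclisation of Z-olefinic β-keto esters, closes both rings to the two cis-fused diastereomers, the (4aR,8aS)-menthyl keto ester F3 and the (4aS,8aR)-menthyl keto ester F4. These differ only in the absolute sense of the decalin and are separated by chromatography or crystallisation, with assignment by X-ray. F3 is converted with Tf2O/i-Pr2NEt (CH2Cl2, −78 °C) into the menthyl enol triflate F5 and with MeMgBr/Fe(acac)3 into the menthyl enoate F6; LiAlH4 (THF, reflux) then gives 10 and releases (−)-menthol.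

Step 8 (propargylation of the hindered, labile allylic bromide). Risks are elimination or SN2′ attack by the basic propargyl anion. The fallback sets out from 11 and comes back at 15. Bromide 11 is alkylated with the soft, non-basic commercial sodium salt of ethyl acetoacetate (THF/DMF, rt) to give ethyl 3-oxo-2-{[(4aR,8aS)-2,5,5,8a-tetramethyl-3,4,4a,5,6,7,8,8a-octahydronaphthalen-1-yl]methyl}butanoate F7. Saponification and decarboxylation (KOH, aq. EtOH, reflux; then H3O+) give the methyl ketone 4-[(4aR,8aS)-2,5,5,8a-tetramethyl-3,4,4a,5,6,7,8,8a-octahydronaphthalen-1-yl]butan-2-one F8. Kinetic enolisation on the methyl side with LiN(i-Pr)2 (THF, −78 °C), trapping with ClP(O)(OEt)2 to the diethyl enol phosphate F9 (not isolated) and elimination with a further 2.2 equiv of LiN(i-Pr)2 give alkyne 15 directly, so step 9 is bypassed as well.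

Step 17 (oxidation to the dienyl aldehyde). Risks are epimerisation of 26 at C2 or isomerisation into conjugation before it is oxidised further. The fallback sets out from 22 and comes back at 28; it moves the oxidation-state change to the small fragment, before the coupling. Palladium-catalysed hydrostannylation of 22 (Bu3SnH, PdCl2(PPh3)2 cat., THF, 0 °C) gives (R,E)-tert-butyldimethyl{[2-methyl-4-(tributylstannyl)but-3-en-1-yl]oxy}silane F10. Bu4NF (THF) frees (R,E)-2-methyl-4-(tributylstannyl)but-3-en-1-ol F11. Buffered Dess–Martin oxidation gives (R,E)-2-methyl-4-(tributylstannyl)but-3-enal F12, Pinnick oxidation gives (R,E)-2-methyl-4-(tributylstannyl)but-3-enoic acid F13, and TMSCHN2 gives methyl (R,E)-2-methyl-4-(tributylstannyl)but-3-enoate F14, whose enantiomeric purity is checked at this stage. Base-free Stille coupling of F14 with vinyl iodide 17 (Pd2(dba)3, AsPh3, NMP, rt) then gives 28 directly and replaces steps 14–19.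

**Further compounds**

F1 | step 3 | (−)-menthyl acetoacetate dianion, sodium lithium salt (not isolated) | [Na+].[Li+].C=C([O-])C=C([O-])O[C@@H]1C[C@H](C)CC[C@H]1C(C)C
F2 | step 3 | (1R,2S,5R)-menthyl (6Z)-7,11-dimethyl-3-oxododeca-6,10-dienoate | CC(C)=CCC/C(C)=C\CCC(=O)CC(=O)O[C@@H]1C[C@H](C)CC[C@H]1C(C)C
F3 | step 3 | (1R,2S,5R)-menthyl (4aR,8aS)-5,5,8a-trimethyl-2-oxodecahydronaphthalene-1-carboxylate (cis-fused, wanted diastereomer) | O=C(O[C@@H]3C[C@H](C)CC[C@H]3C(C)C)C1C(=O)CC[C@@H]2C(C)(C)CCC[C@]12C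
F4 | step 3 | (1R,2S,5R)-menthyl (4aS,8aR)-5,5,8a-trimethyl-2-oxodecahydronaphthalene-1-carboxylate (cis-fused, unwanted diastereomer) | O=C(O[C@@H]3C[C@H](C)CC[C@H]3C(C)C)C1C(=O)CC[C@H]2C(C)(C)CCC[C@@]12C
F5 | step 3 | (1R,2S,5R)-menthyl (4aR,8aS)-5,5,8a-trimethyl-2-{[(trifluoromethyl)sulfonyl]oxy}-3,4,4a,5,6,7,8,8a-octahydronaphthalene-1-carboxylate | O=C(O[C@@H]3C[C@H](C)CC[C@H]3C(C)C)C1=C(OS(=O)(=O)C(F)(F)F)CC[C@@H]2C(C)(C)CCC[C@]12C
F6 | step 3 | (1R,2S,5R)-menthyl (4aR,8aS)-2,5,5,8a-tetramethyl-3,4,4a,5,6,7,8,8a-octahydronaphthalene-1-carboxylate | O=C(O[C@@H]3C[C@H](C)CC[C@H]3C(C)C)C1=C(C)CC[C@@H]2C(C)(C)CCC[C@]12C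
F7 | step 8 | ethyl 3-oxo-2-{[(4aR,8aS)-2,5,5,8a-tetramethyl-3,4,4a,5,6,7,8,8a-octahydronaphthalen-1-yl]methyl}butanoate (C-2 epimers) | CCOC(=O)C(CC1=C(C)CC[C@@H]2C(C)(C)CCC[C@]12C)C(C)=O
F8 | step 8 | 4-[(4aR,8aS)-2,5,5,8a-tetramethyl-3,4,4a,5,6,7,8,8a-octahydronaphthalen-1-yl]butan-2-one | CC(=O)CCC1=C(C)CC[C@@H]2C(C)(C)CCC[C@]12C
F9 | step 8 | diethyl 4-[(4aR,8aS)-2,5,5,8a-tetramethyl-3,4,4a,5,6,7,8,8a-octahydronaphthalen-1-yl]but-1-en-2-yl phosphate (not isolated) | C=C(CCC1=C(C)CC[C@@H]2C(C)(C)CCC[C@]12C)OP(=O)(OCC)OCC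
F10 | step 17 | (R,E)-tert-butyldimethyl{[2-methyl-4-(tributylstannyl)but-3-en-1-yl]oxy}silane | CCCC[Sn](CCCC)(CCCC)/C=C/[C@@H](C)CO[Si](C)(C)C(C)(C)C
F11 | step 17 | (R,E)-2-methyl-4-(tributylstannyl)but-3-en-1-ol | CCCC[Sn](CCCC)(CCCC)/C=C/[C@@H](C)CO
F12 | step 17 | (R,E)-2-methyl-4-(tributylstannyl)but-3-enal | CCCC[Sn](CCCC)(CCCC)/C=C/[C@@H](C)C=O
F13 | step 17 | (R,E)-2-methyl-4-(tributylstannyl)but-3-enoic acid | CCCC[Sn](CCCC)(CCCC)/C=C/[C@@H](C)C(O)=O
F14 | step 17 | methyl (R,E)-2-methyl-4-(tributylstannyl)but-3-enoate | CCCC[Sn](CCCC)(CCCC)/C=C/[C@@H](C)C(=O)OC
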